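**Assumption:** locants follow labdane numbering (C6 carbinol carbon, C17 carboxyl carbon, C16 lactone carbonyl); (R)-2-methylbutanoic acid and ylide 3 are bought as such.

## Retrosynthetic overview

1. Target 15 ⇐ Pinnick oxidation of the C17 enal, after an exo-to-endo shift of a 12(13)-alkylidene lactone; the C6 ester comes from the 6α-alcohol and (R)-2-methylbutanoic acid.
2. 6α-OH ⇐ γ-oxygenation (vinylogous Rubottom) of the silyl dienol ether of the Δ7-17-aldehyde; the axial 4β- and 10β-methyls force α-face attack.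
3. C17–O ⇐ key step: SeO2 ene reaction, then [2,3]-sigmatropic shift of the allylseleninic acid on the Δ7 olefin.
4. C12–C13 ⇐ Wittig reaction of sclareolide lactol with the butyrolactone ylide; Δ7 ⇐ dehydration of the 8α-ol.
5. Rings: rings A and B with C5, C9 and C10 are bought in (+)-sclareolide. The only other ring, the lactone, enters preformed in step 2 and becomes the butenolide in step 8.

## Route

Step 1
Reactants: 1 (+)-sclareolide
Product: 2 sclareolide lactol (8α,12-epoxy-13,14,15,16-tetranorlabdan-12-ol; C12 epimers)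
Conditions: iBu2AlH (1.1 equiv), CH2Cl2, −78 °C; aq. KNaC4H4O6
Reagents that add atoms: none
Why: Partial hydride reduction of the γ-lactone stops at the lactol because the aluminium hemiacetal is stable at −78 °C; C5, C8, C9 and C10 are untouched and the new C12 centre is lost in step 2.

Step 2
Reactants: 2 sclareolide lactol; 3 α-(triphenylphosphoranylidene)-γ-butyrolactone
Product: 4 (12E)-8α-hydroxylabd-12-en-16,15-olide
Conditions: PhMe, PhCO2H (cat.), 100 °C
Reagents that add atoms: none
Why: Wittig olefination of the open hydroxy-aldehyde form of the lactol with a stabilized ylide gives the E-alkylidene lactone, and the hindered tertiary 8α-OH does not add back under neutral conditions.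

Step 3
Reactants: 4 (12E)-8α-hydroxylabd-12-en-16,15-olide
Product: 5 (12E)-labda-7,12-dien-16,15-olide
Conditions: H2SO4 (1 equiv), EtOH, 20 °C; AgNO3–SiO2 chromatography
Reagents that add atoms: none
Why: E1 dehydration of the tertiary alcohol: loss of the axial 7α-H gives the trisubstituted Δ7 olefin, the exocyclic isomer re-enters the cation under protic acid, and the hindered 9α-H is lost only slowly; no stereocentre is formed and C9 is kept.

Step 4
Reactants: 5 (12E)-labda-7,12-dien-16,15-olide
Product: 8 (12E)-17-oxolabda-7,12-dien-16,15-olide, via allylseleninic acid 6 (not isolated), via allylic alcohol 7 (not isolated)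
Conditions: SeO2 (1.5 equiv), 1,4-dioxane/H2O (50:1), 80 °C
Reagents that add atoms: selenium dioxide O=[Se]=O
Why: Riley oxidation: an ene reaction puts selenium on C7 from the open α face with loss of a C17 hydrogen, the [2,3]-sigmatropic shift of 6 then forms the C17–O bond and restores Δ7, and SeO2 takes alcohol 7 on to the enal; the electron-poor lactone olefin does not react and the C7 centre of 6 is transient.

Step 5
Reactants: 8 (12E)-17-oxolabda-7,12-dien-16,15-olide
Product: 9 (12E)-17-(tert-butyldimethylsilyloxy)labda-6,8(17),12-trien-16,15-olide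
Conditions: TBSOTf (1.2 equiv), Et3N (2 equiv), CH2Cl2, −78 to 0 °C
Reagents that add atoms: tert-butyldimethylsilyl trifluoromethanesulfonate CC(C)(C)[Si](C)(C)OS(=O)(=O)C(F)(F)F
Why: Soft enolization: O-silylation of the aldehyde and γ-deprotonation at C6 give the linear silyl dienol ether, since loss of H-9 gives no conjugated enolate and the lactone is not enolized by Et3N.

Step 6
Reactants: 9 (12E)-17-(tert-butyldimethylsilyloxy)labda-6,8(17),12-trien-16,15-olide
Product: 11 (12E)-6α-hydroxy-17-oxolabda-7,12-dien-16,15-olide, via epoxide 10 (not isolated)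
Conditions: mCPBA (1.05 equiv), NaHCO3, CH2Cl2, −20 °C; then 1 M HCl, THF, 0 °C
Reagents that add atoms: 3-chloroperoxybenzoic acid OOC(=O)c1cccc(Cl)c1
Why: Vinylogous Rubottom oxidation: the peracid epoxidizes the distal C6=C7 bond from the α face because the β face at C6 is blocked by the two syn-axial methyls on C4 and C10, and silyloxy-assisted opening with desilylation gives the 6α-hydroxy enal, which sets C6.

Step 7
Reactants: 11 (12E)-6α-hydroxy-17-oxolabda-7,12-dien-16,15-olide; 12 (R)-2-methylbutanoic acid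
Product: 13 (12E)-6α-[(2R)-2-methylbutanoyloxy]-17-oxolabda-7,12-dien-16,15-olide
Conditions: DCC, 4-dimethylaminopyridine (cat.), CH2Cl2, 0 to 20 °C
Reagents that add atoms: none
Why: Steglich esterification acylates the equatorial 6α-OH with retention at C6, and the α-centre of the simple branched acid is not epimerized under these mild conditions.

Step 8
Reactants: 13 (12E)-6α-[(2R)-2-methylbutanoyloxy]-17-oxolabda-7,12-dien-16,15-olide
Product: 14 6α-[(2R)-2-methylbutanoyloxy]-17-oxolabda-7,13-dien-16,15-olide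
Conditions: RhCl3·3H2O (10 mol %), EtOH/H2O (9:1), 75 °C
Reagents that add atoms: none
Why: Rhodium hydride addition and β-hydride elimination (olefin isomerization) move the exocyclic C12=C13 bond into the ring to give the more stable endocyclic butenolide, as 2-alkylidenecyclopentanones give 2-alkylcyclopentenones; the hindered conjugated Δ7 enal stays and no stereocentre is touched.

Step 9
Reactants: 14 6α-[(2R)-2-methylbutanoyloxy]-17-oxolabda-7,13-dien-16,15-olide
Product: 15 6α-[(2R)-2-methylbutanoyloxy]labda-7,13-dien-16,15-olid-17-oic acid (CNP0150853.1)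
Conditions: NaClO2, NaH2PO4, 2-methyl-2-butene, t-BuOH/H2O, 0 to 20 °C
Reagents that add atoms: sodium chlorite [Na+].[O-]Cl=O
Why: Pinnick oxidation converts only the aldehyde to the acid; the butenolide, the allylic ester and all stereocentres are unaffected.

## Compound list

1 | (+)-sclareolide (13,14,15,16-tetranorlabdane-12,8α-olide) | C[C@]12CCCC(C)(C)[C@@H]1CC[C@@]1(C)OC(=O)C[C@H]21 | starting material
2 | sclareolide lactol (8α,12-epoxy-13,14,15,16-tetranorlabdan-12-ol; C12 epimers) | C[C@]12CCCC(C)(C)[C@@H]1CC[C@@]1(C)OC(O)C[C@H]21 | intermediate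
3 | α-(triphenylphosphoranylidene)-γ-butyrolactone | O=C1OCCC1=P(c1ccccc1)(c1ccccc1)c1ccccc1 | starting material
4 | (12E)-8α-hydroxylabd-12-en-16,15-olide | C[C@]12CCCC(C)(C)[C@@H]1CC[C@@](C)(O)[C@@H]2C/C=C1\CCOC1=O | intermediate
5 | (12E)-labda-7,12-dien-16,15-olide | C1C=C(C)[C@H](C/C=C2\CCOC2=O)[C@@]2(C)CCCC(C)(C)[C@H]12 | intermediate
6 | (12E)-7α-(hydroxyseleninyl)labda-8(17),12-dien-16,15-olide (allylseleninic acid) | C1[C@@H]([Se](=O)O)C(=C)[C@H](C/C=C2\CCOC2=O)[C@@]2(C)CCCC(C)(C)[C@H]12 | intermediate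
7 | (12E)-17-hydroxylabda-7,12-dien-16,15-olide | C1C=C(CO)[C@H](C/C=C2\CCOC2=O)[C@@]2(C)CCCC(C)(C)[C@H]12 | intermediate
8 | (12E)-17-oxolabda-7,12-dien-16,15-olide | C1C=C(C=O)[C@H](C/C=C2\CCOC2=O)[C@@]2(C)CCCC(C)(C)[C@H]12 | intermediate
9 | (12E)-17-(tert-butyldimethylsilyloxy)labda-6,8(17),12-trien-16,15-olide (C8=C17 geometry not fixed) | C1=CC(=CO[Si](C)(C)C(C)(C)C)[C@H](C/C=C2\CCOC2=O)[C@@]2(C)CCCC(C)(C)[C@H]12 | intermediate
10 | (12E)-6α,7α-epoxy-17-(tert-butyldimethylsilyloxy)labda-8(17),12-dien-16,15-olide | [C@H]12O[C@H]1C(=CO[Si](C)(C)C(C)(C)C)[C@H](C/C=C3\CCOC3=O)[C@@]3(C)CCCC(C)(C)[C@H]23 | intermediate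
11 | (12E)-6α-hydroxy-17-oxolabda-7,12-dien-16,15-olide | O[C@H]1C=C(C=O)[C@H](C/C=C2\CCOC2=O)[C@@]2(C)CCCC(C)(C)[C@H]12 | intermediate
12 | (R)-2-methylbutanoic acid | CC[C@@H](C)C(=O)O | starting material
13 | (12E)-6α-[(2R)-2-methylbutanoyloxy]-17-oxolabda-7,12-dien-16,15-olide | CC[C@@H](C)C(=O)O[C@H]1C=C(C=O)[C@H](C/C=C2\CCOC2=O)[C@@]2(C)CCCC(C)(C)[C@H]12 | intermediate
14 | 6α-[(2R)-2-methylbutanoyloxy]-17-oxolabda-7,13-dien-16,15-olide | CC[C@@H](C)C(=O)O[C@H]1C=C(C=O)[C@H](CCC2=CCOC2=O)[C@@]2(C)CCCC(C)(C)[C@H]12 | intermediate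
15 | 6α-[(2R)-2-methylbutanoyloxy]labda-7,13-dien-16,15-olid-17-oic acid (CNP0150853.1) | CC[C@@H](C)C(=O)O[C@H]1C=C(C(=O)O)[C@H](CCC2=CCOC2=O)[C@@]2(C)CCCC(C)(C)[C@H]12 | target

## Step count and risks

Total steps: 9. Longest linear sequence: 9 steps, from 1 to 15.

**Step 3 (regiochemistry of the dehydration).** The Δ8(17) and Δ8 olefins may form in larger amounts than expected. The fallback sets out from 4 and comes back at 8. Anti-elimination with SOCl2 and pyridine (CH2Cl2, −78 °C) can only take a methyl hydrogen anti to the equatorial 8α-chlorosulfite and gives the exocyclic olefin (12E)-labda-8(17),12-dien-16,15-olide F1. SeO2 (cat.) with t-BuOOH (CH2Cl2, 20 °C) hydroxylates C7 by the same ene and [2,3]-sigmatropic sequence to give (12E)-7α-hydroxylabda-8(17),12-dien-16,15-olide F2. O3ReOSiPh3 (2 mol %, Et2O, −50 to 0 °C) then moves the oxygen from C7 to C17 by a [3,3]-sigmatropic shift of the allyl perrhenate, towards the endocyclic trisubstituted olefin. This gives alcohol 7, here isolated, and MnO2 (CH2Cl2, 20 °C) oxidizes it to 8.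

**Step 6 (site and face of the dienol ether oxidation).** The one-pot silyl version may attack the enol ether bond or over-oxidize. The fallback sets out from 8 and comes back at 11. Isopropenyl acetate with p-toluenesulfonic acid (cat.) at 90 °C gives the dienyl acetate (12E)-17-acetoxylabda-6,8(17),12-trien-16,15-olide F3. Its enol ester bond is a poor donor, so mCPBA with NaHCO3 (CH2Cl2, 0 °C) epoxidizes only the distal Δ6 bond, again from the α face, to the isolable (12E)-17-acetoxy-6α,7α-epoxylabda-8(17),12-dien-16,15-olide F4. K2CO3 in MeOH at 0 °C cleaves the enol acetate, and the enolate opens the epoxide (E1cB) to give 11.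

**Step 8 (exo-to-endo shift next to an aldehyde and an allylic ester).** The rhodium hydride may be slow or may touch the enal. The fallback sets out from 13 and comes back at 15. Pinnick oxidation first (NaClO2, NaH2PO4, 2-methyl-2-butene) gives (12E)-6α-[(2R)-2-methylbutanoyloxy]labda-7,12-dien-16,15-olid-17-oic acid F5. LiBH(sBu)3 (2.2 equiv, THF, −78 °C; the first equivalent only deprotonates the acid) adds hydride to C12, and PhSeBr traps the lactone enolate to give 6α-[(2R)-2-methylbutanoyloxy]-13-(phenylselanyl)labd-7-en-16,15-olid-17-oic acid F6 (C13 epimers). H2O2 with pyridine (CH2Cl2, 0 to 20 °C) oxidizes selenium, and syn-elimination of the selenoxide into the ring gives 15 directly. Any exocyclic elimination product is F5 and is recycled.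

## Further compounds

F1 | step 3 | (12E)-labda-8(17),12-dien-16,15-olide | C1CC(=C)[C@H](C/C=C2\CCOC2=O)[C@@]2(C)CCCC(C)(C)[C@H]12
F2 | step 3 | (12E)-7α-hydroxylabda-8(17),12-dien-16,15-olide | C1[C@@H](O)C(=C)[C@H](C/C=C2\CCOC2=O)[C@@]2(C)CCCC(C)(C)[C@H]12
F3 | step 6 | (12E)-17-acetoxylabda-6,8(17),12-trien-16,15-olide | C1=CC(=COC(C)=O)[C@H](C/C=C2\CCOC2=O)[C@@]2(C)CCCC(C)(C)[C@H]12
F4 | step 6 | (12E)-17-acetoxy-6α,7α-epoxylabda-8(17),12-dien-16,15-olide | [C@H]12O[C@H]1C(=COC(C)=O)[C@H](C/C=C3\CCOC3=O)[C@@]3(C)CCCC(C)(C)[C@H]23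
F5 | step 8 | (12E)-6α-[(2R)-2-methylbutanoyloxy]labda-7,12-dien-16,15-olid-17-oic acid | CC[C@@H](C)C(=O)O[C@H]1C=C(C(=O)O)[C@H](C/C=C2\CCOC2=O)[C@@]2(C)CCCC(C)(C)[C@H]12
F6 | step 8 | 6α-[(2R)-2-methylbutanoyloxy]-13-(phenylselanyl)labd-7-en-16,15-olid-17-oic acid (C13 epimers) | CC[C@@H](C)C(=O)O[C@H]1C=C(C(=O)O)[C@H](CCC2([Se]c3ccccc3)CCOC2=O)[C@@]2(C)CCCC(C)(C)[C@H]12
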